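The pyran methylene C2 is read as a methoxy carbon. O1–C2 of ring C is the fourth methoxy group of a 2,3,4,5-tetramethoxyphenyl ring A, and C3, flanked by C4 and ring B, is a donor/acceptor carbene carbon. Everything rests on the C2–C3 disconnection. The precursor is an acyclic α-aryl-α-diazoketone (a diazodeoxybenzoin, B-ring hydroquinone masked as bis-TBS ether). A chiral Rh(II) carboxylate drives a 1,6-C–H insertion into the ortho OCH3. In one operation this functionalises a methyl ether, closes the chromanone ring and sets C3. Axial hydride delivery then sets C4 trans to the aryl group, and buffered fluoride frees the hydroquinone.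

Key step: step 6

Remark: isoflavonoid numbering is used (O1, C2, C3, C4, C4a–C8a for rings C/A, primed numbers for ring B), and the target is the 3,4-trans (3S,4R) isomer.
Assumption: the route is written for the Rh2(PTAD)4 enantiomer that delivers the (3S)-ketone.

Step 1
Reactants: 1 1,2,3,4-tetramethoxybenzene
Product: 2 1-(2,3,4,5-tetramethoxyphenyl)ethan-1-one
Conditions: Ac2O, Sc(OTf)3 (cat.), LiClO4, MeNO2, 50 °C
Reagents that add atoms: acetic anhydride, CC(=O)OC(C)=O
Why: Friedel–Crafts acylation: the two free positions of 1 are equivalent, the first acyl group deactivates the ring against a second one, and a halide-free Lewis acid should leave the methoxy group next to the new ketone uncleaved.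

Step 2
Reactants: 3 2,3-dimethoxy-1,4-benzoquinone
Product: 4 5-bromo-2,3-dimethoxybenzene-1,4-diol
Conditions: HBr (33% in AcOH), CH2Cl2, 0 °C, N2
Reagents that add atoms: hydrogen bromide, Br
Why: Hydrohalogenation of a quinone (1,4-addition of HBr, then tautomerisation): C5 and C6 of 3 are equivalent and unsubstituted, so bromide should add there rather than at the methoxy-bearing carbons, and the bromohydroquinone is harder to oxidise than the hydroquinone of 3, which should suppress redox scrambling.

Step 3
Reactants: 4 5-bromo-2,3-dimethoxybenzene-1,4-diol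
Product: 5 1-bromo-2,5-bis(tert-butyldimethylsilyloxy)-3,4-dimethoxybenzene
Conditions: TBSCl, imidazole, DMAP (cat.), DMF, rt to 40 °C
Reagents that add atoms: tert-butyldimethylsilyl chloride, CC(C)(C)[Si](C)(C)Cl
Why: Standard imidazole-promoted silylation of both phenols; silyl ethers are chosen because they carry no C–H bond next to oxygen that could intercept the carbenoid of step 6 and because they leave under neutral conditions at the end.

Step 4
Reactants: 2 1-(2,3,4,5-tetramethoxyphenyl)ethan-1-one; 5 1-bromo-2,5-bis(tert-butyldimethylsilyloxy)-3,4-dimethoxybenzene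
Product: 6 2-[2,5-bis(tert-butyldimethylsilyloxy)-3,4-dimethoxyphenyl]-1-(2,3,4,5-tetramethoxyphenyl)ethan-1-one
Conditions: Pd2(dba)3, Xantphos, K3PO4, toluene, 90 °C
Reagents that add atoms: none
Why: Palladium-catalysed α-arylation of a methyl ketone (Buchwald–Hartwig type), in which the mild base K3PO4 should spare the aryl silyl ethers and the ortho substituent of 5 should hold the reaction at monoarylation.

Step 5
Reactants: 6 2-[2,5-bis(tert-butyldimethylsilyloxy)-3,4-dimethoxyphenyl]-1-(2,3,4,5-tetramethoxyphenyl)ethan-1-one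
Product: 7 2-diazo-2-[2,5-bis(tert-butyldimethylsilyloxy)-3,4-dimethoxyphenyl]-1-(2,3,4,5-tetramethoxyphenyl)ethan-1-one
Conditions: p-ABSA, DBU, dry MeCN, 0 °C to rt
Reagents that add atoms: 4-acetamidobenzenesulfonyl azide, CC(=O)Nc1ccc(cc1)S(=O)(=O)N=[N+]=[N-]
Why: Regitz diazo transfer: the doubly activated methylene of the deoxybenzoin is acidic enough for DBU, and exclusion of water should protect the aryl silyl ethers from the amidine base.

Step 6
Reactants: 7 2-diazo-2-[2,5-bis(tert-butyldimethylsilyloxy)-3,4-dimethoxyphenyl]-1-(2,3,4,5-tetramethoxyphenyl)ethan-1-one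
Product: 9 (3S)-3-[2,5-bis(tert-butyldimethylsilyloxy)-3,4-dimethoxyphenyl]-6,7,8-trimethoxychroman-4-one, via rhodium carbenoid 8 (not isolated)
Conditions: Rh2(PTAD)4 (1 mol %) in the antipode that leads to (3S)-9, 4 Å MS, 2,2-dimethylbutane/PhCF3, slow addition of 7, rt to 40 °C
Reagents that add atoms: none
Why: Rh(II) expels N2 from 7 to give the donor/acceptor carbenoid 8, whose electrophilic C3 takes up a C–H bond of the neighbouring OCH3 in a concerted, hydride-transfer-like three-centre insertion that makes C2–C3 and C3–H at once. The closest known reactions are the Rh(II)-carboxylate-catalysed cyclisation of α-diazoketones of O-alkylsalicylic acids to chroman-4-ones, the insertion of aryl-substituted carbenoids into methyl ethers, and the use of Rh2(PTAD)4 with α-aryl-α-diazoketones. The one ring closed is the pyranone, by a 1,6-C–H insertion in which the carbene carbon and the C–H carbon both become ring members (C3, C4, C4a, C8a, O1, C2). The new stereocentre C3 is the former carbene carbon, so its configuration is fixed by the face of the carbenoid that the chiral phthalimido-adamantylacetate ligand wall leaves open. Insertion must beat reversible oxonium-ylide formation at the same oxygen, 1,5-insertion on the B-ring side and dimerisation; this is secured because a methyl group has no easy [1,2]-shift, the silyl ethers offer no C–H next to the 2'-oxygen, the C8 methoxy group twists the reacting OCH3 out of the ring plane towards C3, and 7 is added slowly. Neutral, aprotic conditions should keep the enolisable C3–H centre intact.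

Step 7
Reactants: 9 (3S)-3-[2,5-bis(tert-butyldimethylsilyloxy)-3,4-dimethoxyphenyl]-6,7,8-trimethoxychroman-4-one
Product: 10 (3S,4R)-3-[2,5-bis(tert-butyldimethylsilyloxy)-3,4-dimethoxyphenyl]-6,7,8-trimethoxychroman-4-ol (3,4-trans)
Conditions: NaBH4, CeCl3·7H2O, MeOH/THF, −40 °C; cold aq. NaHCO3 quench
Reagents that add atoms: none
Why: Luche reduction: the small, hard hydride should attack the half-chair of 9 (3-aryl group pseudo-equatorial) along the axial trajectory, as borohydrides do with flavanones and isoflavanones, which places the new C4–OH pseudo-equatorial and trans to the aryl group (4R), while the weakly acidic cerium medium and the low temperature should prevent enolisation at C3.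

Step 8
Reactants: 10 (3S,4R)-3-[2,5-bis(tert-butyldimethylsilyloxy)-3,4-dimethoxyphenyl]-6,7,8-trimethoxychroman-4-ol
Product: 11 (3S,4R)-3-(2,5-dihydroxy-3,4-dimethoxyphenyl)-6,7,8-trimethoxychroman-4-ol (target)
Conditions: TBAF, AcOH, degassed THF, 0 °C, argon
Reagents that add atoms: none
Why: Fluoride-induced cleavage of the two aryl silyl ethers, buffered with AcOH and run under argon so that neither acid (ionisation of the C4 benzylic alcohol and capture by the 2'-OH) nor base and air (oxidation of the hydroquinone) can act on 11, and no stereocentre is touched.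

Compound list
1 | 1,2,3,4-tetramethoxybenzene | COc1ccc(OC)c(OC)c1OC | starting material
2 | 1-(2,3,4,5-tetramethoxyphenyl)ethan-1-one | CC(=O)c1cc(OC)c(OC)c(OC)c1OC | intermediate
3 | 2,3-dimethoxy-1,4-benzoquinone | COC1=C(OC)C(=O)C=CC1=O | starting material
4 | 5-bromo-2,3-dimethoxybenzene-1,4-diol | COc1c(O)cc(Br)c(O)c1OC | intermediate
5 | 1-bromo-2,5-bis(tert-butyldimethylsilyloxy)-3,4-dimethoxybenzene | COc1c(O[Si](C)(C)C(C)(C)C)cc(Br)c(O[Si](C)(C)C(C)(C)C)c1OC | intermediate
6 | 2-[2,5-bis(tert-butyldimethylsilyloxy)-3,4-dimethoxyphenyl]-1-(2,3,4,5-tetramethoxyphenyl)ethan-1-one | COc1cc(C(=O)Cc2cc(O[Si](C)(C)C(C)(C)C)c(OC)c(OC)c2O[Si](C)(C)C(C)(C)C)c(OC)c(OC)c1OC | intermediate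
7 | 2-diazo-2-[2,5-bis(tert-butyldimethylsilyloxy)-3,4-dimethoxyphenyl]-1-(2,3,4,5-tetramethoxyphenyl)ethan-1-one | COc1cc(C(=O)C(=[N+]=[N-])c2cc(O[Si](C)(C)C(C)(C)C)c(OC)c(OC)c2O[Si](C)(C)C(C)(C)C)c(OC)c(OC)c1OC | intermediate
8 | rhodium carbenoid derived from 7 (catalyst ligands omitted) | COc1cc(C(=O)C(=[Rh])c2cc(O[Si](C)(C)C(C)(C)C)c(OC)c(OC)c2O[Si](C)(C)C(C)(C)C)c(OC)c(OC)c1OC | intermediate
9 | (3S)-3-[2,5-bis(tert-butyldimethylsilyloxy)-3,4-dimethoxyphenyl]-6,7,8-trimethoxychroman-4-one | COc1cc2c(c(OC)c1OC)OC[C@H](c1cc(O[Si](C)(C)C(C)(C)C)c(OC)c(OC)c1O[Si](C)(C)C(C)(C)C)C2=O | intermediate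
10 | (3S,4R)-3-[2,5-bis(tert-butyldimethylsilyloxy)-3,4-dimethoxyphenyl]-6,7,8-trimethoxychroman-4-ol | COc1cc2c(c(OC)c1OC)OC[C@H](c1cc(O[Si](C)(C)C(C)(C)C)c(OC)c(OC)c1O[Si](C)(C)C(C)(C)C)[C@H]2O | intermediate
11 | (3S,4R)-3-(2,5-dihydroxy-3,4-dimethoxyphenyl)-6,7,8-trimethoxychroman-4-ol | COc1cc2c(c(OC)c1OC)OC[C@H](c1cc(O)c(OC)c(OC)c1O)[C@H]2O | target

Total step count: 8
Longest linear sequence: 7 steps (3 → 4 → 5 → 6 → 7 → 9 → 10 → 11)

Steps most likely to fail

1. Step 6 (key step). The carbenoid may be diverted by attack on the lone pair of the same methoxy oxygen or by dimerisation, or the catalyst may discriminate poorly between the carbenoid faces. The fallback sets out from 6 and comes back at 9, and closes the same C2–C3 bond by polar chemistry. BCl3 (CH2Cl2, −78 to 0 °C) should remove only the methyl group of the methoxy oxygen chelated to the ketone and give the ortho-hydroxydeoxybenzoin F1. CH2BrCl and Cs2CO3 (DMF) should then tie the phenoxide and the enolate oxygen together as the cyclic enol acetal F2; any material alkylated at carbon is already the next compound. Me2AlCl (CH2Cl2, −78 °C) should trigger a Petasis–Ferrier rearrangement (aluminium enolate plus aryloxycarbenium ion, recombination at carbon) to the racemic isoflavanone F3. TMSOTf/Et3N should give the silyl enol ether F4. Catalytic enantioselective protonation (BINOL-derived N-triflyl thiophosphoramide, PhOH, toluene, low temperature), as known for silyl enol ethers of α-aryl cyclic ketones, should return 9.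

2. Step 7. Facial selectivity may be poor because of reaction through the conformer with an axial 3-aryl group, or C3 may epimerise under the basicity of the borohydride. The fallback sets out from 9 and comes back at 10, and replaces direct trans reduction by a cis-selective reduction followed by inversion. L-Selectride (THF, −78 °C) should attack anti to the aryl group and give the cis-(3S,4S)-alcohol F5. A Mitsunobu reaction with 4-nitrobenzoic acid (PPh3, DIAD, toluene, 0 °C) should invert C4 to the trans-(3S,4R)-4-nitrobenzoate F6. An ionising pathway would be attacked anti to the aryl group as well. Brief methanolysis (K2CO3, MeOH, 0 °C) should then give 10.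

3. Step 4. The aryl silyl ethers may be lost to hot phosphate, oxidative addition of the electron-rich, ortho-substituted bromide may be slow, or a second arylation may occur. The fallback sets out from 5 and 1 and comes back at 6; it avoids a basic ketone enolate and forms the C4–C4a bond last, so 2 is no longer needed. Zinc insertion into 4-(bromoacetyl)morpholine gives the Reformatsky reagent F7. This reagent should couple with 5 at room temperature (Pd(dba)2, Q-Phos, THF, Negishi type) to the morpholine amide F8. Directed ortho-lithiation of 1 (n-BuLi, TMEDA, THF, 0 °C) gives the aryllithium F9. Its addition to F8 in the presence of LaCl3·2LiCl (−78 °C, to suppress enolisation) should stop at the ketone stage and give 6.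

Further compounds
F1 | step 6 | 2-[2,5-bis(tert-butyldimethylsilyloxy)-3,4-dimethoxyphenyl]-1-(2-hydroxy-3,4,5-trimethoxyphenyl)ethan-1-one | COc1cc(C(=O)Cc2cc(O[Si](C)(C)C(C)(C)C)c(OC)c(OC)c2O[Si](C)(C)C(C)(C)C)c(O)c(OC)c1OC
F2 | step 6 | (Z)-4-[2,5-bis(tert-butyldimethylsilyloxy)-3,4-dimethoxybenzylidene]-6,7,8-trimethoxy-4H-1,3-benzodioxine | COc1cc2c(c(OC)c1OC)OCO/C2=C\c1cc(O[Si](C)(C)C(C)(C)C)c(OC)c(OC)c1O[Si](C)(C)C(C)(C)C
F3 | step 6 | rac-3-[2,5-bis(tert-butyldimethylsilyloxy)-3,4-dimethoxyphenyl]-6,7,8-trimethoxychroman-4-one | COc1cc2c(c(OC)c1OC)OCC(c1cc(O[Si](C)(C)C(C)(C)C)c(OC)c(OC)c1O[Si](C)(C)C(C)(C)C)C2=O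
F4 | step 6 | 3-[2,5-bis(tert-butyldimethylsilyloxy)-3,4-dimethoxyphenyl]-6,7,8-trimethoxy-4-(trimethylsilyloxy)-2H-chromene | COc1cc2c(c(OC)c1OC)OCC(c1cc(O[Si](C)(C)C(C)(C)C)c(OC)c(OC)c1O[Si](C)(C)C(C)(C)C)=C2O[Si](C)(C)C
F5 | step 7 | (3S,4S)-3-[2,5-bis(tert-butyldimethylsilyloxy)-3,4-dimethoxyphenyl]-6,7,8-trimethoxychroman-4-ol (3,4-cis) | COc1cc2c(c(OC)c1OC)OC[C@H](c1cc(O[Si](C)(C)C(C)(C)C)c(OC)c(OC)c1O[Si](C)(C)C(C)(C)C)[C@@H]2O
F6 | step 7 | (3S,4R)-3-[2,5-bis(tert-butyldimethylsilyloxy)-3,4-dimethoxyphenyl]-6,7,8-trimethoxychroman-4-yl 4-nitrobenzoate | COc1cc2c(c(OC)c1OC)OC[C@H](c1cc(O[Si](C)(C)C(C)(C)C)c(OC)c(OC)c1O[Si](C)(C)C(C)(C)C)[C@H]2OC(=O)c1ccc(cc1)[N+](=O)[O-]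
F7 | step 4 | bromo[2-(morpholin-4-yl)-2-oxoethyl]zinc | Br[Zn]CC(=O)N1CCOCC1
F8 | step 4 | 2-[2,5-bis(tert-butyldimethylsilyloxy)-3,4-dimethoxyphenyl]-1-(morpholin-4-yl)ethan-1-one | COc1c(O[Si](C)(C)C(C)(C)C)cc(CC(=O)N2CCOCC2)c(O[Si](C)(C)C(C)(C)C)c1OC
F9 | step 4 | (2,3,4,5-tetramethoxyphenyl)lithium | [Li]c1cc(OC)c(OC)c(OC)c1OC
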